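The route first adjusts oxidation levels in reverse (hydroquinone from quinone from dimethyl ether, both ketones from carbinols). It then cuts the side chain at C1–C2 (benzyl–alkenyl) and at C3–CH3 in one operation, back to a terminal alkyne diol, a benzylic chloride and AlMe3. Earlier cuts are the propargyl–carbinol bond, the prenyl arm (allyl–carbinol bond plus an alkene exchange), and the C=C bond of a cis-bicyclo[3.3.0]octene silyl enol ether, which supplies both arms.
Enabling feature: in the chain C1H2 (benzylic)–C2H=C3(CH3)–C4H2, the C3 methyl and C1 lie on the same side of the double bond (E, with C1 trans to C4). This is the pattern left by syn addition of CH3 and a metal to a terminal C2≡C3 alkyne, followed by replacement of the metal on C2 by the benzylic carbon with retention.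
Forward order: the purchased five-membered ring A is kept throughout. A cyclopropane and a second five-membered ring B close together by carbenoid addition, the cyclopropane is opened reductively, and ring B is cleaved by ozone to an aldehyde arm and an acid arm. A temporary six-membered lactone (ring C) tells the arms apart and is opened by propargylation, after which the chain is joined to the arene.
Stereochemistry: a CBS reduction sets one carbinol, and the Johnson–Claisen shift passes it suprafacially to the first quaternary carbon (R). The tethered cyclopropanation sets the neighbouring quaternary carbon (R, methyls cis). Regiospecific enolate trapping keeps a skeleton chiral whose parent ketone would be meso. The carbinol epimers disappear on oxidation.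

Key step: step 16

Assumption: carbinol and lactol carbons that later become carbonyl groups are carried as epimer mixtures and drawn without configuration. Chain locants C1–C4 count from the benzylic CH2.

Step 1
Reactants: 1 2,3-dimethylcyclopent-2-en-1-one
Product: 2 (1R)-2,3-dimethylcyclopent-2-en-1-ol
Conditions: (S)-Me-CBS oxazaborolidine (C18H20BNO, 10 mol %), BH3·SMe2, THF, −20 °C; MeOH, then aqueous work-up
Reagents that add atoms: none
Why: Corey–Bakshi–Shibata reduction: the ketone binds to the catalyst boron with its CH2 side next to the B-methyl group and the methyl-substituted alkene arm pointing away as the large group, so the borane held on nitrogen delivers hydride to one carbonyl face only and C1 should be set as R, with 1,2-reduction as is usual for alpha-substituted cyclopentenones.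

Step 2
Reactants: 2 (1R)-2,3-dimethylcyclopent-2-en-1-ol; 3 triethyl orthoacetate
Product: 5 ethyl 2-[(1R)-1,2-dimethylcyclopent-2-en-1-yl]acetate, via ketene acetal 4 (not isolated)
Conditions: 3 (excess), EtCO2H (cat), 140 °C, EtOH distilled off
Reagents that add atoms: triethyl orthoacetate (compound 3), CCOC(C)(OCC)OCC
Why: Johnson–Claisen rearrangement: acid-catalysed exchange and loss of ethanol give ketene acetal 4, and because its [3,3] shift runs within the five-membered ring the new C–C bond can form only on the face of C3 from which the C1–O bond departs, so the carbinol configuration is handed on to the first quaternary centre (R) while the alkene moves to the former C1=C2 position.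

Step 3
Reactants: 5 ethyl 2-[(1R)-1,2-dimethylcyclopent-2-en-1-yl]acetate
Product: 6 2-[(1R)-1,2-dimethylcyclopent-2-en-1-yl]acetic acid
Conditions: NaOH, MeOH–H2O, reflux; aq HCl
Reagents that add atoms: sodium hydroxide, [Na+].[OH-]
Why: Ester saponification of an acetate arm, in which the only stereocentre is quaternary and cannot epimerise and the trisubstituted alkene is inert to hydroxide.

Step 4
Reactants: 6 2-[(1R)-1,2-dimethylcyclopent-2-en-1-yl]acetic acid
Product: 8 1-diazo-3-[(1R)-1,2-dimethylcyclopent-2-en-1-yl]propan-2-one, via acid chloride 7 (not isolated)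
Conditions: (COCl)2, DMF (cat), CH2Cl2, 0 °C to rt; concentrate; CH2N2 (excess), Et2O, 0 °C
Reagents that add atoms: oxalyl chloride, O=C(Cl)C(=O)Cl (chlorine of 7 only); diazomethane, C=[N+]=[N-]
Why: Acylation of diazomethane by acid chloride 7 (the opening stage of the Arndt–Eistert sequence), in which surplus diazomethane takes up the hydrogen chloride so that the diazoketone is not turned into a chloromethyl ketone.

Step 5
Reactants: 8 1-diazo-3-[(1R)-1,2-dimethylcyclopent-2-en-1-yl]propan-2-one
Product: 9 (1S,2R,5R,8S)-1,5-dimethyltricyclo[3.3.0.0(2,8)]octan-3-one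
Conditions: Rh2(OAc)4 (1 mol %), CH2Cl2, rt, slow addition of 8
Reagents that add atoms: none
Why: Intramolecular rhodium-carbenoid cyclopropanation of a gamma,delta-unsaturated diazoketone: the short tether lets the carbenoid reach the ring alkene only on the face that carries the side chain, so the second quaternary centre (C1) and both cyclopropane CH centres (C2, C8) are fixed by the existing centre C5 and the two methyl groups end up cis.

Step 6
Reactants: 9 (1S,2R,5R,8S)-1,5-dimethyltricyclo[3.3.0.0(2,8)]octan-3-one
Product: 11 {[(3aS,6aR)-3a,6a-dimethyl-1,3a,4,5,6,6a-hexahydropentalen-2-yl]oxy}trimethylsilane, via lithium enolate 10 (not isolated)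
Conditions: Li, NH3(l)–THF, −78 to −33 °C; NH3 evaporated; Me3SiCl, Et3N, THF, −78 to 0 °C
Reagents that add atoms: lithium, [Li] (in 10 only); chlorotrimethylsilane, C[Si](C)(C)Cl
Why: Dissolving-metal cleavage of a conjugated cyclopropyl ketone with enolate trapping: the C2–C8 bond lies outside the cyclopentanone ring, overlaps with the carbonyl pi system and releases a secondary rather than a tertiary carbanion, so it should break selectively, and enolate 10, whose double bond points only to the former carbene carbon, is silylated with no proton donor present, which preserves the chirality of a skeleton whose parent ketone would be meso.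

Step 7
Reactants: 11 {[(3aS,6aR)-3a,6a-dimethyl-1,3a,4,5,6,6a-hexahydropentalen-2-yl]oxy}trimethylsilane
Product: 13 2-[(1R,2R)-2-formyl-1,2-dimethylcyclopentyl]acetic acid, via silyl ester aldehyde 12 (not isolated)
Conditions: O3, CH2Cl2, −78 °C; Me2S, −78 °C to rt; THF–H2O
Reagents that add atoms: ozone, [O-][O+]=O
Why: Ozonolysis of a silyl enol ether with reductive work-up: the electron-rich C2=C3 bond is the only alkene present, its oxygen-bearing carbon emerges as silyl ester 12 (hydrolysed to the acid by water) and its CH carbon as an aldehyde on a quaternary carbon that cannot epimerise.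

Step 8
Reactants: 13 2-[(1R,2R)-2-formyl-1,2-dimethylcyclopentyl]acetic acid; 14 allylmagnesium bromide
Product: 16 (4aR,7aR)-4a,7a-dimethyl-1-(prop-2-en-1-yl)hexahydrocyclopenta[c]pyran-3(1H)-one (C1 epimers), via hydroxy acid 15 (not isolated)
Conditions: 14 (2.5 equiv), THF, −78 to 0 °C; aq HCl; p-TsOH·H2O (cat), CH2Cl2, rt
Reagents that add atoms: allylmagnesium bromide (compound 14), C=CC[Mg]Br
Why: Grignard addition followed by acid-catalysed lactonisation: the first equivalent of 14 turns the acid into an unreactive magnesium carboxylate, the second adds to the neopentyl-type aldehyde through the compact six-membered allyl transfer, and the cis arrangement of the two arms lets hydroxy acid 15 close to the six-membered lactone, the new carbinol centre being left uncontrolled because step 17 turns it into a ketone.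

Step 9
Reactants: 16 (4aR,7aR)-4a,7a-dimethyl-1-(prop-2-en-1-yl)hexahydrocyclopenta[c]pyran-3(1H)-one; 17 2-methylbut-2-ene
Product: 18 (4aR,7aR)-4a,7a-dimethyl-1-(3-methylbut-2-en-1-yl)hexahydrocyclopenta[c]pyran-3(1H)-one (C1 epimers)
Conditions: 17 (large excess), second-generation Grubbs catalyst RuCl2(=CHPh)(PCy3)(H2IMes) (3 mol %), CH2Cl2, 40 °C
Reagents that add atoms: 2-methylbut-2-ene (compound 17), CC=C(C)C
Why: Olefin cross metathesis of a monosubstituted alkene with excess 2-methylbut-2-ene, a standard way of turning an allyl into a prenyl group that sidesteps the gamma attack (reverse prenylation) expected of prenyl-metal reagents on the aldehyde, with escaping propene driving the exchange.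

Step 10
Reactants: 18 (4aR,7aR)-4a,7a-dimethyl-1-(3-methylbut-2-en-1-yl)hexahydrocyclopenta[c]pyran-3(1H)-one
Product: 19 (4aR,7aR)-4a,7a-dimethyl-1-(3-methylbut-2-en-1-yl)octahydrocyclopenta[c]pyran-3-ol (epimers at C1 and C3)
Conditions: i-Bu2AlH, CH2Cl2, −78 °C; aq potassium sodium tartrate
Reagents that add atoms: none
Why: Partial reduction of a lactone with i-Bu2AlH, in which the tetrahedral aluminium alkoxide persists at low temperature and gives the lactol only on work-up while the isolated alkene is not touched.

Step 11
Reactants: 19 (4aR,7aR)-4a,7a-dimethyl-1-(3-methylbut-2-en-1-yl)octahydrocyclopenta[c]pyran-3-ol; 20 propargyl bromide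
Product: 21 1-[(1R,2R)-2-(2-hydroxypent-4-yn-1-yl)-1,2-dimethylcyclopentyl]-4-methylpent-3-en-1-ol (both carbinols as epimers)
Conditions: 20, Zn dust, THF, 0 °C; then 19, 0 °C to rt; aq NH4Cl
Reagents that add atoms: propargyl bromide (compound 20), BrCC#C
Why: Barbier-type zinc propargylation of a lactol: the zinc lactolate opens to the aldehyde and allenylzinc bromide adds through its gamma carbon (SE2' via a cyclic transition state) to give the homopropargylic rather than the allenic alcohol, the new carbinol centre again being uncontrolled and erased in step 17.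

Step 12
Reactants: 22 4-methoxy-2-methylphenol
Product: 23 2-hydroxy-5-methoxy-3-methylbenzaldehyde
Conditions: MgCl2, Et3N, (CH2O)n, MeCN, reflux; aq HCl
Reagents that add atoms: paraformaldehyde (as formaldehyde), C=O
Why: Magnesium-mediated ortho-formylation of a phenol (Casnati–Skattebøl reaction): the magnesium phenoxide delivers formaldehyde to the only free ortho position and a second formaldehyde accepts hydride from the benzylic alkoxide, so the carbon lands where plain electrophilic substitution of the dimethyl ether would not put it.

Step 13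
Reactants: 23 2-hydroxy-5-methoxy-3-methylbenzaldehyde
Product: 24 2,5-dimethoxy-3-methylbenzaldehyde
Conditions: MeI, K2CO3, DMF, rt
Reagents that add atoms: iodomethane, CI
Why: Williamson ether synthesis on the acidic salicylaldehyde hydroxyl, the only nucleophilic site in the molecule.

Step 14
Reactants: 24 2,5-dimethoxy-3-methylbenzaldehyde
Product: 25 (2,5-dimethoxy-3-methylphenyl)methanol
Conditions: NaBH4, MeOH, 0 °C
Reagents that add atoms: none
Why: Borohydride reduction of an aromatic aldehyde, with no other reducible group present.

Step 15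
Reactants: 25 (2,5-dimethoxy-3-methylphenyl)methanol
Product: 26 2,5-dimethoxy-3-methylbenzyl chloride
Conditions: SOCl2, CH2Cl2, 0 °C; used without storage
Reagents that add atoms: thionyl chloride, O=S(Cl)Cl
Why: Chlorodehydroxylation through the chlorosulfite, which is fast for an electron-rich benzylic alcohol and leaves only gaseous coproducts, so the solvolysis-prone chloride can be taken on directly.

Step 16
Reactants: 21 1-[(1R,2R)-2-(2-hydroxypent-4-yn-1-yl)-1,2-dimethylcyclopentyl]-4-methylpent-3-en-1-ol; 26 2,5-dimethoxy-3-methylbenzyl chloride; 27 trimethylaluminium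
Product: 29 1-[(1R,2R)-2-[(4E)-6-(2,5-dimethoxy-3-methylphenyl)-2-hydroxy-4-methylhex-4-en-1-yl]-1,2-dimethylcyclopentyl]-4-methylpent-3-en-1-ol (carbinol epimers), via alkenylalane 28 (not isolated)
Conditions: 27 (5 equiv), Cp2ZrCl2 (0.3 equiv), CH2Cl2, 0 °C to rt; volatiles removed in vacuo; THF; 26, NiCl2(PPh3)2 (5 mol %) + n-BuLi (10 mol %), rt; 1 M HCl, 0 °C
Reagents that add atoms: trimethylaluminium (compound 27), C[Al](C)C
Why: After both hydroxyls have been capped as dimethylaluminium alkoxides, the methylzirconocene species formed from Cp2ZrCl2 and AlMe3 adds CH3 and metal to the same face of the C2≡C3 triple bond, methyl to the internal C3 and metal to the terminal C2, and exchange with aluminium gives alkenylalane 28 (C3–CH3 bond). Zerovalent nickel, made from NiCl2(PPh3)2 and n-BuLi, then inserts into the benzylic C–Cl bond of 26, receives the alkenyl ligand from aluminium and couples the two carbon ligands with the geometry at C2 unchanged (C2–C1 bond). The closest known reaction type is the Negishi zirconium-catalysed carboalumination of terminal alkynes, free but-3-yn-1-ols included, joined to the nickel-catalysed benzylation of alkenylalanes that serves for the side chains of prenylated quinones. No ring closes and no stereocentre is formed; the only stereochemical element is the alkene, where syn addition plus retention places the C3 methyl and C1 on the same side, which is the E geometry of the target. The step needs regioselectivity (the unsubstituted alkyne terminus takes the bulky metal), chemoselectivity (the trisubstituted prenyl alkene does not carbometalate) and alkenyl-over-methyl transfer to nickel (the sp2 ligand migrates faster, and free AlMe3 is pumped off before the coupling). With both future carbonyl carbons still at the alkoxide level there is no acidic alpha hydrogen and no drive for the new alkene to migrate, and keeping the alane at or below room temperature avoids alkoxide-assisted E-to-Z drift.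

Step 17
Reactants: 29 1-[(1R,2R)-2-[(4E)-6-(2,5-dimethoxy-3-methylphenyl)-2-hydroxy-4-methylhex-4-en-1-yl]-1,2-dimethylcyclopentyl]-4-methylpent-3-en-1-ol
Product: 30 (4E)-6-(2,5-dimethoxy-3-methylphenyl)-1-[(1R,2R)-1,2-dimethyl-2-(4-methylpent-3-enoyl)cyclopentyl]-4-methylhex-4-en-2-one
Conditions: Dess–Martin periodinane (3 equiv), pyridine, CH2Cl2, 0 °C to rt
Reagents that add atoms: none
Why: Dess–Martin oxidation under pyridine buffering, a near-neutral method that also reaches the neopentyl carbinol, leaves both beta,gamma-alkenes out of conjugation and merges all carbinol epimers into one diketone.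

Step 18
Reactants: 30 (4E)-6-(2,5-dimethoxy-3-methylphenyl)-1-[(1R,2R)-1,2-dimethyl-2-(4-methylpent-3-enoyl)cyclopentyl]-4-methylhex-4-en-2-one
Product: 31 2-[(2E)-6-[(1R,2R)-1,2-dimethyl-2-(4-methylpent-3-enoyl)cyclopentyl]-3-methyl-5-oxohex-2-en-1-yl]-6-methylcyclohexa-2,5-diene-1,4-dione
Conditions: (NH4)2Ce(NO3)6, MeCN–H2O, 0 °C, short contact time
Reagents that add atoms: water, O
Why: Oxidative demethylation of a 1,4-dimethoxyarene by tetravalent cerium: the electron-rich ring gives up electrons far faster than the trisubstituted alkenes, water attacks the two methoxy-bearing carbons and methanol leaves, as is routine for prenylated quinones.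

Step 19
Reactants: 31 2-[(2E)-6-[(1R,2R)-1,2-dimethyl-2-(4-methylpent-3-enoyl)cyclopentyl]-3-methyl-5-oxohex-2-en-1-yl]-6-methylcyclohexa-2,5-diene-1,4-dione
Product: 32 (4E)-6-(2,5-dihydroxy-3-methylphenyl)-1-[(1R,2R)-1,2-dimethyl-2-(4-methylpent-3-enoyl)cyclopentyl]-4-methylhex-4-en-2-one (CNP0294415.1)
Conditions: Na2S2O4, Et2O–H2O, rt, under argon
Reagents that add atoms: none
Why: Dithionite reduction of a benzoquinone in a neutral two-phase medium, which stops at the hydroquinone and leaves ketones, alkenes and both quaternary centres untouched.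

Compound list
1 | 2,3-dimethylcyclopent-2-en-1-one | CC1=C(C)C(=O)CC1 | starting material
2 | (1R)-2,3-dimethylcyclopent-2-en-1-ol | CC1=C(C)[C@H](O)CC1 | intermediate
3 | triethyl orthoacetate | CCOC(C)(OCC)OCC | starting material
4 | (3R)-3-[(1-ethoxyethenyl)oxy]-1,2-dimethylcyclopent-1-ene (ketene acetal) | CC1=C(C)[C@H](OC(=C)OCC)CC1 | intermediate
5 | ethyl 2-[(1R)-1,2-dimethylcyclopent-2-en-1-yl]acetate | CC1=CCC[C@]1(C)CC(=O)OCC | intermediate
6 | 2-[(1R)-1,2-dimethylcyclopent-2-en-1-yl]acetic acid | CC1=CCC[C@]1(C)CC(=O)O | intermediate
7 | 2-[(1R)-1,2-dimethylcyclopent-2-en-1-yl]acetyl chloride | CC1=CCC[C@]1(C)CC(=O)Cl | intermediate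
8 | 1-diazo-3-[(1R)-1,2-dimethylcyclopent-2-en-1-yl]propan-2-one | CC1=CCC[C@]1(C)CC(=O)C=[N+]=[N-] | intermediate
9 | (1S,2R,5R,8S)-1,5-dimethyltricyclo[3.3.0.0(2,8)]octan-3-one | O=C1C[C@@]2(C)CC[C@H]3[C@@H]1[C@@]23C | intermediate
10 | lithium (3aS,6aR)-3a,6a-dimethyl-1,3a,4,5,6,6a-hexahydropentalen-2-olate | [Li]OC1=C[C@]2(C)CCC[C@]2(C)C1 | intermediate
11 | {[(3aS,6aR)-3a,6a-dimethyl-1,3a,4,5,6,6a-hexahydropentalen-2-yl]oxy}trimethylsilane | C[Si](C)(C)OC1=C[C@]2(C)CCC[C@]2(C)C1 | intermediate
12 | trimethylsilyl 2-[(1R,2R)-2-formyl-1,2-dimethylcyclopentyl]acetate | O=C[C@]1(C)CCC[C@]1(C)CC(=O)O[Si](C)(C)C | intermediate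
13 | 2-[(1R,2R)-2-formyl-1,2-dimethylcyclopentyl]acetic acid | O=C[C@]1(C)CCC[C@]1(C)CC(=O)O | intermediate
14 | allylmagnesium bromide | C=CC[Mg]Br | starting material
15 | 2-[(1R,2R)-2-(1-hydroxybut-3-en-1-yl)-1,2-dimethylcyclopentyl]acetic acid (carbinol epimers) | C=CCC(O)[C@]1(C)CCC[C@]1(C)CC(=O)O | intermediate
16 | (4aR,7aR)-4a,7a-dimethyl-1-(prop-2-en-1-yl)hexahydrocyclopenta[c]pyran-3(1H)-one (C1 epimers) | C=CCC2[C@]1(C)CCC[C@]1(C)CC(=O)O2 | intermediate
17 | 2-methylbut-2-ene | CC=C(C)C | starting material
18 | (4aR,7aR)-4a,7a-dimethyl-1-(3-methylbut-2-en-1-yl)hexahydrocyclopenta[c]pyran-3(1H)-one (C1 epimers) | CC(C)=CCC2[C@]1(C)CCC[C@]1(C)CC(=O)O2 | intermediate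
19 | (4aR,7aR)-4a,7a-dimethyl-1-(3-methylbut-2-en-1-yl)octahydrocyclopenta[c]pyran-3-ol (C1 and C3 epimers) | CC(C)=CCC2[C@]1(C)CCC[C@]1(C)CC(O)O2 | intermediate
20 | propargyl bromide | BrCC#C | starting material
21 | 1-[(1R,2R)-2-(2-hydroxypent-4-yn-1-yl)-1,2-dimethylcyclopentyl]-4-methylpent-3-en-1-ol (carbinol epimers) | CC(C)=CCC(O)[C@]1(C)CCC[C@]1(C)CC(O)CC#C | intermediate
22 | 4-methoxy-2-methylphenol | Cc1cc(OC)ccc1O | starting material
23 | 2-hydroxy-5-methoxy-3-methylbenzaldehyde | COc1cc(C)c(O)c(C=O)c1 | intermediate
24 | 2,5-dimethoxy-3-methylbenzaldehyde | COc1cc(C)c(OC)c(C=O)c1 | intermediate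
25 | (2,5-dimethoxy-3-methylphenyl)methanol | COc1cc(C)c(OC)c(CO)c1 | intermediate
26 | 2,5-dimethoxy-3-methylbenzyl chloride | COc1cc(C)c(OC)c(CCl)c1 | intermediate
27 | trimethylaluminium | C[Al](C)C | starting material
28 | (E)-alkenyl(dimethyl)alane of 21 with both oxygens as dimethylaluminium alkoxides | CC(C)=CCC(O[Al](C)C)[C@]1(C)CCC[C@]1(C)CC(O[Al](C)C)C/C(C)=C/[Al](C)C | intermediate
29 | 1-[(1R,2R)-2-[(4E)-6-(2,5-dimethoxy-3-methylphenyl)-2-hydroxy-4-methylhex-4-en-1-yl]-1,2-dimethylcyclopentyl]-4-methylpent-3-en-1-ol (carbinol epimers) | CC(C)=CCC(O)[C@]1(C)CCC[C@]1(C)CC(O)C/C(C)=C/Cc1cc(OC)cc(C)c1OC | intermediate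
30 | (4E)-6-(2,5-dimethoxy-3-methylphenyl)-1-[(1R,2R)-1,2-dimethyl-2-(4-methylpent-3-enoyl)cyclopentyl]-4-methylhex-4-en-2-one | CC(C)=CCC(=O)[C@]1(C)CCC[C@]1(C)CC(=O)C/C(C)=C/Cc1cc(OC)cc(C)c1OC | intermediate
31 | 2-[(2E)-6-[(1R,2R)-1,2-dimethyl-2-(4-methylpent-3-enoyl)cyclopentyl]-3-methyl-5-oxohex-2-en-1-yl]-6-methylcyclohexa-2,5-diene-1,4-dione | CC(C)=CCC(=O)[C@]1(C)CCC[C@]1(C)CC(=O)C/C(C)=C/CC1=CC(=O)C=C(C)C1=O | intermediate
32 | (4E)-6-(2,5-dihydroxy-3-methylphenyl)-1-[(1R,2R)-1,2-dimethyl-2-(4-methylpent-3-enoyl)cyclopentyl]-4-methylhex-4-en-2-one (CNP0294415.1) | CC(C)=CCC(=O)[C@]1(C)CCC[C@]1(C)CC(=O)C/C(C)=C/Cc1cc(O)cc(C)c1O | target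

Total step count: 19. Longest linear sequence: 15 (steps 1–11 and 16–19). Steps 12–15 form the four-step arene branch.

Steps most likely to fail

Step 16. The alane carries two aluminium alkoxides, so it may hand its alkenyl group to nickel sluggishly. Methyl transfer to the benzyl–nickel intermediate or homocoupling of the benzylic chloride could then take over. The fallback keeps the same two bonds but splits the operation and reverses the polarity at the C1–C2 seam. It sets out from 21, which is carboaluminated as before to 28 and quenched with iodine to give the vinyl iodide 1-[(1R,2R)-2-[(4E)-2-hydroxy-5-iodo-4-methylpent-4-en-1-yl]-1,2-dimethylcyclopentyl]-4-methylpent-3-en-1-ol F2. Chloride 26 is converted with zinc dust and LiCl in THF into (2,5-dimethoxy-3-methylbenzyl)zinc chloride F3. A Negishi coupling of the two with Pd(PPh3)4 in THF comes back to the route at 29. Benzylic zinc chlorides are protonated only slowly by alcohols, so the diol can stay unprotected.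

Step 6. Stray proton transfer during removal of ammonia or during silylation would let the enolate equilibrate through the meso ketone and erode the enantiomeric purity. Trapping could also be incomplete. The fallback moves the source of asymmetry from substrate memory to a chiral reagent. It sets out from 9, which is reduced with Li in NH3 and quenched with NH4Cl to give the meso ketone cis-3a,6a-dimethylhexahydropentalen-2(1H)-one F1. This ketone is desymmetrised by enantioselective deprotonation with C2-symmetric lithium bis(1-phenylethyl)amide of the required handedness and Me3SiCl as internal quench in THF at −100 °C, coming back at 11. The sense of induction would be checked by correlation with material from the main route.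

Step 18. The acidic, oxidising medium may push one of the beta,gamma-alkenes into conjugation with its ketone or start an aldol closure of the 1,5-diketone. The fallback changes the order of events so that no ketone ever meets tetravalent cerium. It sets out from 29, which is treated with (NH4)2Ce(NO3)6 in MeCN–H2O to give the quinone diol 2-[(2E)-5-hydroxy-6-[(1R,2R)-2-(1-hydroxy-4-methylpent-3-en-1-yl)-1,2-dimethylcyclopentyl]-3-methylhex-2-en-1-yl]-6-methylcyclohexa-2,5-diene-1,4-dione F4. Both carbinols of this compound are then oxidised with Dess–Martin periodinane and pyridine, to which the quinone is inert, coming back at 31.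

Further compounds
F1 | step 6 | cis-3a,6a-dimethylhexahydropentalen-2(1H)-one (meso, 3aR,6aS) | O=C1C[C@]2(C)CCC[C@]2(C)C1
F2 | step 16 | 1-[(1R,2R)-2-[(4E)-2-hydroxy-5-iodo-4-methylpent-4-en-1-yl]-1,2-dimethylcyclopentyl]-4-methylpent-3-en-1-ol (carbinol epimers) | CC(C)=CCC(O)[C@]1(C)CCC[C@]1(C)CC(O)C/C(C)=C/I
F3 | step 16 | (2,5-dimethoxy-3-methylbenzyl)zinc chloride | COc1cc(C)c(OC)c(C[Zn]Cl)c1
F4 | step 18 | 2-[(2E)-5-hydroxy-6-[(1R,2R)-2-(1-hydroxy-4-methylpent-3-en-1-yl)-1,2-dimethylcyclopentyl]-3-methylhex-2-en-1-yl]-6-methylcyclohexa-2,5-diene-1,4-dione (carbinol epimers) | CC(C)=CCC(O)[C@]1(C)CCC[C@]1(C)CC(O)C/C(C)=C/CC1=CC(=O)C=C(C)C1=O
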